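**Retrosynthetic overview**

- The tetralin half is the acid isomer of the oxolane half: the oxolane C2–O1 bond is cleaved and C2 is bonded to the carbon para to OMe of the C4 benzyl ring. Both halves therefore come from one twofold-symmetric 5,5'-linked bis(oxolane), and tetralin ring B is closed last, on one arm only, after one biaryl phenol is mesylated.
- The feature that carries the plan: in each oxolane (O1, C2–C5) the C2 aryl, C3 CH2OH (C9) and C4 benzyl groups are mutually cis and the C4 OH is trans to C9. This is the outcome of an anti SN2 opening at C3 of a C3–C4 oxirane that lies trans to the C2 aryl group, so C3–C9 is disconnected on both arms to a bis-epoxide and a vinyl nucleophile (masked CH2OH).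
- The bis-epoxide comes from peracid epoxidation of a bis(2,5-dihydrofuran), closed twice by ring-closing metathesis of the bis-ether formed from an (R,R)-bis(aryl vinyl carbinol) and a 2-(arylmethyl)allyl chloride.
- The carbinols come from double enantioselective vinylation of divanillin dibenzyl ether; only these two centres need reagent control.
- Ring order: biaryl (bought), two dihydrofurans, two oxiranes, two oxolanes, tetralin ring B.

Key step: step 8

Assumption: divanillin is taken as purchasable (otherwise it is one oxidative coupling from vanillin). The 1,2-trans aryl/CH2OH relation of the tetralin is the one a cationic Friedel–Crafts closure gives whatever the configuration at the oxolane C2. TIPS = tri(propan-2-yl)silyl.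

**Step 1**
Reactants: 1 4-bromo-2-methoxyphenol
Product: 2 (4-bromo-2-methoxyphenoxy)tri(propan-2-yl)silane
Conditions: TIPSCl, imidazole, DMF, rt
Reagents that add atoms: chlorotri(propan-2-yl)silane (TIPSCl), CC(C)[Si](Cl)(C(C)C)C(C)C
Why: Imidazole-promoted O-silylation of a phenol, the TIPS ether being chosen because it withstands Grignard reagents, hydride, peracid, hydrogenolysis and dilute acid and so stays orthogonal to the benzyl ethers that will mask the biaryl phenols.

**Step 2**
Reactants: 2 (4-bromo-2-methoxyphenoxy)tri(propan-2-yl)silane; 3 3-chloro-2-(chloromethyl)prop-1-ene (3 equiv)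
Product: 5 {4-[2-(chloromethyl)prop-2-en-1-yl]-2-methoxyphenoxy}tri(propan-2-yl)silane, via arylmagnesium bromide 4 (not isolated)
Conditions: Mg, I2 (cat.), THF, 50 °C; then added to 3, CuI (5 mol%), THF, −20 → 0 °C
Reagents that add atoms: magnesium, [Mg] (enters 4 only)
Why: Magnesium insertion into the aryl bromide followed by copper-catalysed allylic substitution (SN2 and SN2' give the same product on this symmetrical dichloride) should deliver the 2-(arylmethyl)allyl chloride, the excess of 3 suppressing double arylation.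

**Step 3**
Reactants: 6 divanillin
Product: 7 6,6'-bis(benzyloxy)-5,5'-dimethoxybiphenyl-3,3'-dicarbaldehyde
Conditions: BnBr, K2CO3, DMF, 60 °C
Reagents that add atoms: benzyl bromide, BrCc1ccccc1
Why: Williamson benzylation of the two acidic biaryl phenols, giving ethers that survive every later step up to the hydrogenolysis and are then removed without touching the silyl ethers.

**Step 4**
Reactants: 7 6,6'-bis(benzyloxy)-5,5'-dimethoxybiphenyl-3,3'-dicarbaldehyde; 8 vinylmagnesium bromide
Product: 10 (R,R)-bis(allylic alcohol), via divinylzinc 9 (not isolated)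
Conditions: 8 (6 equiv), ZnCl2 (3 equiv), THF/Et2O, 0 °C; 1,4-dioxane, filter; then 7, (2R)-(+)-3-exo-(dimethylamino)isoborneol [(+)-DAIB, 10 mol%], toluene, −10 °C; aq NH4Cl
Reagents that add atoms: zinc chloride, Cl[Zn]Cl (zinc enters 9 only)
Why: Amino-alcohol-catalysed enantioselective organozinc addition to an aromatic aldehyde, run twice in one molecule, in which the zinc chelate of (+)-DAIB should deliver vinyl to the Re face of each formyl group to set both (R) carbinol centres, while any addition of the wrong sense is drained mainly into the separable meso diol so that the twofold-symmetric diol should be of high enantiomeric purity.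

**Step 5**
Reactants: 10 (R,R)-bis(allylic alcohol); 5 {4-[2-(chloromethyl)prop-2-en-1-yl]-2-methoxyphenoxy}tri(propan-2-yl)silane (2.4 equiv)
Product: 11 (R,R)-bis(diene ether), each carbinol oxygen carrying CH2–C(=CH2)–CH2–Ar' (Ar' = 3-methoxy-4-TIPSO-phenyl)
Conditions: NaH, Bu4NI (cat.), THF, 0 → 45 °C
Reagents that add atoms: none
Why: Double Williamson etherification of the sodium alkoxides with a reactive allylic chloride under iodide catalysis, in which the carbinol C–O bonds are not broken and both (R) centres are therefore retained.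

**Step 6**
Reactants: 11 (R,R)-bis(diene ether)
Product: 12 bis[(2R)-2-aryl-4-(arylmethyl)-2,5-dihydrofuran]
Conditions: second-generation Grubbs catalyst (H2IMes)(PCy3)Cl2Ru=CHPh (5 mol% per ring), 1,4-benzoquinone (10 mol%), CH2Cl2 (0.01 M), 40 °C
Reagents that add atoms: none
Why: Double ring-closing metathesis between a monosubstituted and a 1,1-disubstituted alkene should close each five-membered 2,5-dihydrofuran with loss of ethene, the carbinol centre becoming C2 unchanged and benzoquinone suppressing ruthenium hydride alkene migration.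

**Step 7**
Reactants: 12 bis[(2R)-2-aryl-4-(arylmethyl)-2,5-dihydrofuran]
Product: 13 bis(2-aryl-4-benzyl-3,4-epoxyoxolane), oxirane oxygen trans to the C2 aryl group on both rings
Conditions: mCPBA (2.4 equiv), NaHCO3, CH2Cl2, 0 °C
Reagents that add atoms: 3-chloroperoxybenzoic acid (mCPBA), OOC(=O)c1cccc(Cl)c1
Why: Prilezhaev epoxidation of the electron-rich trisubstituted C3=C4 bond, in which the peracid should approach each nearly flat ring from the face opposite the C2 aryl group so that C3 and C4 are set by substrate control with the oxirane oxygen trans to aryl, the bicarbonate buffer protecting the acid-sensitive oxirane.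

**Step 8**
Reactants: 13 bis(2-aryl-4-benzyl-3,4-epoxyoxolane); 8 vinylmagnesium bromide (6 equiv)
Product: 14 bis[(2R,3R,4S)-2-aryl-3-ethenyl-4-hydroxy-4-(arylmethyl)oxolane]
Conditions: CuI (30 mol%), THF, −30 → 0 °C; aq NH4Cl/NH3
Reagents that add atoms: none
Why: CuI and the Grignard reagent form a vinylcuprate whose monovalent copper attacks C3 of each oxirane from the side opposite the C3–O bond (SN2, inversion), and the resulting trivalent vinyl(alkyl)copper alkoxide reductively eliminates to form the C3–C9 bond; the closest known reaction type is the copper-catalysed Grignard opening of trisubstituted and cyclopentene-type epoxides at the less substituted carbon. No ring is closed: each oxirane is opened and each oxolane is kept. C3 is set by inversion, so the vinyl group ends cis to the C2 aryl group because the oxirane oxygen was trans to it, while C4 keeps its configuration with OH trans to vinyl and the benzyl group cis, which is the all-cis carbon array of the target. The step needs attack at C3 and not at C4, which is secured by C4 being fully substituted (no SN2 there) and by the soft cuprate, which does not promote ionisation or Meinwald rearrangement at the tertiary C4–O bond. It also needs the nucleophile to enter on the face shared with the C2 aryl and C4 benzyl groups, which is the real risk and is met by a small sp2 group and an excess of reagent. Benzyl and aryl silyl ethers are inert to the reagent.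

**Step 9**
Reactants: 14 bis[(2R,3R,4S)-2-aryl-3-ethenyl-4-hydroxy-4-(arylmethyl)oxolane]
Product: 16 bis[(2R,3R,4S)-2-aryl-4-hydroxy-3-(hydroxymethyl)-4-(arylmethyl)oxolane], via dialdehyde 15 (not isolated)
Conditions: OsO4 (5 mol%), NaIO4 (8 equiv), 2,6-lutidine, 1,4-dioxane/H2O 3:1, rt; extract; then NaBH4, MeOH/CH2Cl2, −20 °C
Reagents that add atoms: sodium periodate, [Na+].[O-]I(=O)(=O)=O; water, O
Why: Lemieux–Johnson cleavage (osmylation, then periodate glycol fission under lutidine buffering) should turn each vinyl group into a formyl group, and immediate borohydride reduction gives the C9 hydroxymethyl group before the C3 centre, alpha to the aldehyde, can epimerise, so no stereocentre is formed or lost.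

**Step 10**
Reactants: 16 bis[(2R,3R,4S)-2-aryl-4-hydroxy-3-(hydroxymethyl)-4-(arylmethyl)oxolane]
Product: 17 the corresponding 2,2'-biphenol (both biaryl OH free, both Ar' still O-TIPS)
Conditions: H2 (1 atm), 10% Pd/C, EtOAc, rt, stopped at complete debenzylation
Reagents that add atoms: none
Why: Catalytic hydrogenolysis should cleave the two aryl benzyl ethers faster than the cyclic benzylic C2–O1 bonds in a neutral aprotic solvent and leaves the aryl silyl ethers alone, so only the two biaryl phenols are freed.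

**Step 11**
Reactants: 17 2,2'-biphenol
Product: 18 mono-methanesulfonate of the 2,2'-biphenol
Conditions: MsCl (1.0 equiv), K2CO3 (1.1 equiv), acetone, 0 °C
Reagents that add atoms: methanesulfonyl chloride, CS(=O)(=O)Cl
Why: Sulfonylation of a phenoxide, in which carbonate ionises only the 2,2'-biphenol (its monoanion is stabilised by the O–H···O hydrogen bond and the second ionisation is disfavoured), so one equivalent of MsCl should mesylate one biaryl oxygen and leave the un-ionised aliphatic alcohols untouched.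

**Step 12**
Reactants: 18 mono-methanesulfonate
Product: 19 oxolane–tetralin compound (mesylated arm unchanged; the other arm now a (1S,2S,3S)-1-aryl-3-hydroxy-2,3-bis(hydroxymethyl)tetralin)
Conditions: CF3CO2H (5 equiv), CH2Cl2, −10 → 0 °C; then NaHCO3, MeOH
Reagents that add atoms: none
Why: Acid should ionise the benzylic C2–O1 bond only in the oxolane whose aryl group keeps a free para hydroxyl (para-quinone-methide-type cation), the mesylated aryl group being too electron-poor, and the C4 benzyl ring then closes six-membered ring B through its carbon para to OMe in an intramolecular Friedel–Crafts alkylation (the known acid isomerisation of 2-aryl-4-benzyloxolane lignans to aryltetralins), the new C1 centre being set trans to the C2 hydroxymethyl group by that neighbouring centre with the aryl group pseudo-equatorial.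

**Step 13**
Reactants: 19 oxolane–tetralin compound
Product: 20 CNP0344108.1
Conditions: KOH, MeOH/H2O 4:1, 50 °C, argon; then pH 7 phosphate buffer
Reagents that add atoms: none
Why: Hydroxide should cleave the aryl methanesulfonate at sulfur and the two aryl silyl ethers at silicon, each with a phenoxide leaving group, while the alcohols, methyl ethers and oxolane are stable to base at this temperature and the neutral work-up avoids acid that would cyclise the second oxolane.

**Compound list**

1 | 4-bromo-2-methoxyphenol | COc1cc(Br)ccc1O | starting material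
2 | (4-bromo-2-methoxyphenoxy)tri(propan-2-yl)silane | COc1cc(Br)ccc1O[Si](C(C)C)(C(C)C)C(C)C | intermediate
3 | 3-chloro-2-(chloromethyl)prop-1-ene | ClCC(=C)CCl | starting material
4 | {3-methoxy-4-[tri(propan-2-yl)silyloxy]phenyl}magnesium bromide (not isolated) | COc1cc([Mg]Br)ccc1O[Si](C(C)C)(C(C)C)C(C)C | intermediate
5 | {4-[2-(chloromethyl)prop-2-en-1-yl]-2-methoxyphenoxy}tri(propan-2-yl)silane | COc1cc(CC(=C)CCl)ccc1O[Si](C(C)C)(C(C)C)C(C)C | intermediate
6 | divanillin (6,6'-dihydroxy-5,5'-dimethoxybiphenyl-3,3'-dicarbaldehyde) | COc1cc(C=O)cc(-c2cc(C=O)cc(OC)c2O)c1O | starting material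
7 | 6,6'-bis(benzyloxy)-5,5'-dimethoxybiphenyl-3,3'-dicarbaldehyde | COc1cc(C=O)cc(-c2cc(C=O)cc(OC)c2OCc2ccccc2)c1OCc1ccccc1 | intermediate
8 | vinylmagnesium bromide | C=C[Mg]Br | starting material
9 | divinylzinc (not isolated) | C=C[Zn]C=C | intermediate
10 | (1R,1'R)-1,1'-[6,6'-bis(benzyloxy)-5,5'-dimethoxybiphenyl-3,3'-diyl]di(prop-2-en-1-ol) | COc1cc([C@H](O)C=C)cc(-c2cc([C@H](O)C=C)cc(OC)c2OCc2ccccc2)c1OCc1ccccc1 | intermediate
11 | 2,2'-bis(benzyloxy)-3,3'-dimethoxy-5,5'-bis[(1R)-1-({2-[(3-methoxy-4-TIPSO-phenyl)methyl]prop-2-en-1-yl}oxy)prop-2-en-1-yl]biphenyl | COc1cc([C@H](OCC(=C)Cc2ccc(O[Si](C(C)C)(C(C)C)C(C)C)c(OC)c2)C=C)cc(-c2cc([C@H](OCC(=C)Cc3ccc(O[Si](C(C)C)(C(C)C)C(C)C)c(OC)c3)C=C)cc(OC)c2OCc2ccccc2)c1OCc1ccccc1 | intermediate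
12 | 2,2'-bis(benzyloxy)-3,3'-dimethoxy-5,5'-bis[(2R)-4-[(3-methoxy-4-TIPSO-phenyl)methyl]-2,5-dihydrofuran-2-yl]biphenyl | COc1cc([C@@H]2OCC(Cc3ccc(O[Si](C(C)C)(C(C)C)C(C)C)c(OC)c3)=C2)cc(-c2cc([C@@H]3OCC(Cc4ccc(O[Si](C(C)C)(C(C)C)C(C)C)c(OC)c4)=C3)cc(OC)c2OCc2ccccc2)c1OCc1ccccc1 | intermediate
13 | bis-epoxide: each arm a 2-aryl-4-[(3-methoxy-4-TIPSO-phenyl)methyl]-3,4-epoxyoxolane, (2S,3S,4R) in oxolane numbering [(1R,4S,5S)-3,6-dioxabicyclo[3.1.0]hexane], oxirane oxygen trans to the C2 aryl group; biaryl oxygens benzylated (the C2 letter differs from 12 only through CIP priority) | COc1cc([C@@H]2OC[C@@]3(Cc4ccc(O[Si](C(C)C)(C(C)C)C(C)C)c(OC)c4)O[C@@H]23)cc(-c2cc([C@@H]3OC[C@@]4(Cc5ccc(O[Si](C(C)C)(C(C)C)C(C)C)c(OC)c5)O[C@@H]34)cc(OC)c2OCc2ccccc2)c1OCc1ccccc1 | intermediate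
14 | 2,2'-bis(benzyloxy)-3,3'-dimethoxy-5,5'-bis[(2R,3R,4S)-3-ethenyl-4-hydroxy-4-[(3-methoxy-4-TIPSO-phenyl)methyl]oxolan-2-yl]biphenyl (aryl, vinyl and benzyl all cis; OH trans to vinyl) | COc1cc([C@@H]2OC[C@](O)(Cc3ccc(O[Si](C(C)C)(C(C)C)C(C)C)c(OC)c3)[C@@H]2C=C)cc(-c2cc([C@@H]3OC[C@](O)(Cc4ccc(O[Si](C(C)C)(C(C)C)C(C)C)c(OC)c4)[C@@H]3C=C)cc(OC)c2OCc2ccccc2)c1OCc1ccccc1 | intermediate
15 | the bis[(2R,3R,4S)-3-formyl] analogue of 14 (not isolated) | COc1cc([C@@H]2OC[C@](O)(Cc3ccc(O[Si](C(C)C)(C(C)C)C(C)C)c(OC)c3)[C@@H]2C=O)cc(-c2cc([C@@H]3OC[C@](O)(Cc4ccc(O[Si](C(C)C)(C(C)C)C(C)C)c(OC)c4)[C@@H]3C=O)cc(OC)c2OCc2ccccc2)c1OCc1ccccc1 | intermediate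
16 | 2,2'-bis(benzyloxy)-3,3'-dimethoxy-5,5'-bis[(2R,3R,4S)-4-hydroxy-3-(hydroxymethyl)-4-[(3-methoxy-4-TIPSO-phenyl)methyl]oxolan-2-yl]biphenyl | COc1cc([C@@H]2OC[C@](O)(Cc3ccc(O[Si](C(C)C)(C(C)C)C(C)C)c(OC)c3)[C@@H]2CO)cc(-c2cc([C@@H]3OC[C@](O)(Cc4ccc(O[Si](C(C)C)(C(C)C)C(C)C)c(OC)c4)[C@@H]3CO)cc(OC)c2OCc2ccccc2)c1OCc1ccccc1 | intermediate
17 | 3,3'-dimethoxy-5,5'-bis[(2R,3R,4S)-4-hydroxy-3-(hydroxymethyl)-4-[(3-methoxy-4-TIPSO-phenyl)methyl]oxolan-2-yl]biphenyl-2,2'-diol | COc1cc([C@@H]2OC[C@](O)(Cc3ccc(O[Si](C(C)C)(C(C)C)C(C)C)c(OC)c3)[C@@H]2CO)cc(-c2cc([C@@H]3OC[C@](O)(Cc4ccc(O[Si](C(C)C)(C(C)C)C(C)C)c(OC)c4)[C@@H]3CO)cc(OC)c2O)c1O | intermediate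
18 | mono-methanesulfonate of 17 (one biaryl OH as OSO2CH3) | COc1cc([C@@H]2OC[C@](O)(Cc3ccc(O[Si](C(C)C)(C(C)C)C(C)C)c(OC)c3)[C@@H]2CO)cc(-c2cc([C@@H]3OC[C@](O)(Cc4ccc(O[Si](C(C)C)(C(C)C)C(C)C)c(OC)c4)[C@@H]3CO)cc(OC)c2O)c1OS(C)(=O)=O | intermediate
19 | biaryl in which the mesylated ring keeps its (2R,3R,4S)-oxolane and the free-phenol ring carries a (1S,2S,3S)-3-hydroxy-2,3-bis(hydroxymethyl)-6-methoxy-7-TIPSO-1,2,3,4-tetrahydronaphthalen-1-yl group | COc1cc(C[C@@]2(O)CO[C@@H](c3cc(OC)c(OS(C)(=O)=O)c(-c4cc([C@H]5c6cc(O[Si](C(C)C)(C(C)C)C(C)C)c(OC)cc6C[C@@](O)(CO)[C@@H]5CO)cc(OC)c4O)c3)[C@H]2CO)ccc1O[Si](C(C)C)(C(C)C)C(C)C | intermediate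
20 | CNP0344108.1: 5,5'-linked biaryl of a (2R,3R,4S)-2-aryl-4-hydroxy-4-(4-hydroxy-3-methoxybenzyl)-3-(hydroxymethyl)oxolane and a (1S,2S,3S)-1-aryl-3,7-dihydroxy-2,3-bis(hydroxymethyl)-6-methoxytetralin | COc1cc(C[C@@]2(O)CO[C@@H](c3cc(OC)c(O)c(-c4cc([C@H]5c6cc(O)c(OC)cc6C[C@@](O)(CO)[C@@H]5CO)cc(OC)c4O)c3)[C@H]2CO)ccc1O | target

**Totals**

Total step count: 13. Longest linear sequence: 11 steps (6 to 20 through steps 3–13; the branch 1 to 5, steps 1–2, joins at step 5 and is equally long).

**Steps most likely to fail**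

1. Step 8. The cuprate may fail to reach C3 on the face it shares with the C2 aryl and C4 benzyl groups; if the opening is slow, magnesium halide may instead open or rearrange the tertiary C4–O bond. Fallback: form the C3–C9 bond with a rod-shaped sp nucleophile under Lewis acid activation. Starting from 13, lithium (trimethylsilyl)acetylide and BF3·OEt2 in THF at −78 °C (anti opening at the less substituted oxirane carbon) should give the bis(trimethylsilylethynyl) diol F1. AgNO3 (cat.) in aqueous acetone then removes the alkynyl silyl groups without touching the aryl silyl ethers to give the bis(ethynyl) diol F2. Semihydrogenation with H2 over Pd/CaCO3 poisoned with Pb(OAc)2, with quinoline, returns to the route at 14.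

2. Step 7. The peracid may show poor facial selectivity; each ring selects independently, so the share of the wanted trans,trans isomer falls with the square of the single-ring selectivity. Fallback: replace substrate control by reagent control. Starting from 12, a Shi epoxidation with the fructose-derived chiral ketone (the enantiomer whose dioxirane is matched to the face anti to the aryl group), KHSO5 and K2CO3 in MeCN/dimethoxymethane/H2O at 0 °C should give 13 directly; no new compound arises (F0).

3. Step 11. The sulfonylation may lose mono-selectivity (bis-mesylate) or phenol-over-alcohol selectivity (mesylation at C9–OH). Fallback: give up the differentiation and rely on partial conversion. Starting from 17, Bu4NF/AcOH in THF removes both silyl groups to give the free bis(oxolane) tetraphenol F3. Dilute CF3CO2H in CH2Cl2/MeCN at 0 °C, stopped at partial conversion, then cyclises one arm to give the target 20 directly, which is separated from recovered F3 (recycled) and the doubly cyclised isomer. This costs material and exposes the surviving oxolane to acid, which is why it is only the reserve.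

**Further compounds**

F1 | step 8 | 3,3''-bis[2-(trimethylsilyl)ethynyl] analogue of 14 (alkynyl in place of vinyl at each oxolane C3) | COc1cc([C@@H]2OC[C@](O)(Cc3ccc(O[Si](C(C)C)(C(C)C)C(C)C)c(OC)c3)[C@@H]2C#C[Si](C)(C)C)cc(-c2cc([C@@H]3OC[C@](O)(Cc4ccc(O[Si](C(C)C)(C(C)C)C(C)C)c(OC)c4)[C@@H]3C#C[Si](C)(C)C)cc(OC)c2OCc2ccccc2)c1OCc1ccccc1
F2 | step 8 | bis(3-ethynyl) analogue of 14 | COc1cc([C@@H]2OC[C@](O)(Cc3ccc(O[Si](C(C)C)(C(C)C)C(C)C)c(OC)c3)[C@@H]2C#C)cc(-c2cc([C@@H]3OC[C@](O)(Cc4ccc(O[Si](C(C)C)(C(C)C)C(C)C)c(OC)c4)[C@@H]3C#C)cc(OC)c2OCc2ccccc2)c1OCc1ccccc1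
F0 | step 7 | none | none
F3 | step 11 | 3,3'-dimethoxy-5,5'-bis[(2R,3R,4S)-4-hydroxy-4-(4-hydroxy-3-methoxybenzyl)-3-(hydroxymethyl)oxolan-2-yl]biphenyl-2,2'-diol | COc1cc([C@@H]2OC[C@](O)(Cc3ccc(O)c(OC)c3)[C@@H]2CO)cc(-c2cc([C@@H]3OC[C@](O)(Cc4ccc(O)c(OC)c4)[C@@H]3CO)cc(OC)c2O)c1O
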